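**Retrosynthetic overview**

1. Endgame, read backwards: the C6 ketone comes from a C6–OTBS group (unveiled and oxidised last under neutral conditions, because C5 is α to it); the aryl ether comes from a palladium-catalysed C–O coupling of the neopentyl C1–CH2OH with 7-bromocoumarin; CH2OH comes from CHO; saturated ring A comes from a C3=C4 olefin.
2. Key disconnection: the ring-fusion bond C4a–C8a and the C1–C2 bond are cut together (intramolecular Diels–Alder retron), opening rings A and B at once to an acyclic (2E,8E,10E)-2,7,8-trimethyl-6-silyloxydodeca-2,8,10-trienal.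
3. Enabling feature: ring A (C1, C2, C3, C4, C4a, C8a) is a cyclohexane whose quaternary C1 carries a one-carbon oxygenated arm (CH2OAr, a reduced CHO that activates a C1=C8a dienophile), and the four ring-B carbons C5–C8 are exactly the tether joining fusion carbons C4a (diene terminus) and C8a (dienophile carbon).
4. Only two stereocentres enter the cyclisation (C6–O and C5–CH3, a syn pair from an auxiliary-controlled aldol); they relay configuration to C1, C2, C4a and C8a.
5. The trienal is built linearly (aldol, alkyne, methylalumination/iodination, cross-metathesis with methacrolein, Suzuki coupling); rings A and B then form together in one step, and the coumarin ring is purchased.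

Key step: step 9

Remark on the chemistry (numbering and one assumption): decalin numbering of the target is used (C1 = quaternary C bearing CH2OAr and CH3, C2 = CHCH3, C4a = angular C–CH3, C5 = CHCH3, C6 = C=O, C8a = fusion CH), open-chain intermediates keep their own chain numbering; the C5 methyl is assumed to be the equatorial epimer, only modestly favoured at equilibrium, so it is set kinetically and the ketone is made last without acid or base.

**Route**

Step 1
Reactants: 1 (4S)-4-benzyl-1,3-thiazolidine-2-thione; 2 propanoyl chloride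
Product: 3 1-[(4S)-4-benzyl-2-sulfanylidene-1,3-thiazolidin-3-yl]propan-1-one
Conditions: Et3N, DMAP (cat.), CH2Cl2, 0 °C → rt
Reagents that add atoms: none
Why: N-acylation of the thiazolidinethione nitrogen by the acid chloride, which leaves the auxiliary stereocentre untouched.

Step 2
Reactants: 3 1-[(4S)-4-benzyl-2-sulfanylidene-1,3-thiazolidin-3-yl]propan-1-one; 4 pent-4-enal
Product: 6 (2S,3R)-1-[(4S)-4-benzyl-2-sulfanylidene-1,3-thiazolidin-3-yl]-3-hydroxy-2-methylhept-6-en-1-one, via trichlorotitanium (Z)-enolate 5 (not isolated)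
Conditions: TiCl4 (1.05 equiv), iPr2NEt (1.1 equiv), NMP (1 equiv), CH2Cl2, 0 °C; then 4, 0 °C; aq. NH4Cl
Reagents that add atoms: none
Why: Titanium-enolate aldol of an N-acylthiazolidinethione (Crimmins-type, non-chelated "Evans-syn" mode), in which the (Z)-enolate reacts through a Zimmerman–Traxler chair on the face away from the benzyl group and so should set C2 (S) and C3 (R) syn.

Step 3
Reactants: 6 (2S,3R)-1-[(4S)-4-benzyl-2-sulfanylidene-1,3-thiazolidin-3-yl]-3-hydroxy-2-methylhept-6-en-1-one
Product: 7 (2S,3R)-1-[(4S)-4-benzyl-2-sulfanylidene-1,3-thiazolidin-3-yl]-3-[(tert-butyldimethylsilyl)oxy]-2-methylhept-6-en-1-one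
Conditions: TBSOTf, 2,6-lutidine, CH2Cl2, −78 → 0 °C
Reagents that add atoms: tert-butyldimethylsilyl trifluoromethanesulfonate, CC(C)(C)[Si](C)(C)OS(=O)(=O)C(F)(F)F
Why: Silylation of the secondary alcohol with a silyl triflate and a hindered base, fast enough at low temperature to avoid retro-aldol cleavage.

Step 4
Reactants: 7 (2S,3R)-1-[(4S)-4-benzyl-2-sulfanylidene-1,3-thiazolidin-3-yl]-3-[(tert-butyldimethylsilyl)oxy]-2-methylhept-6-en-1-one
Product: 8 (2S,3R)-3-[(tert-butyldimethylsilyl)oxy]-2-methylhept-6-enal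
Conditions: iBu2AlH (1.5 equiv), CH2Cl2, −78 °C; aq. Rochelle salt
Reagents that add atoms: none
Why: Partial reduction of the activated N-acylthiazolidinethione by DIBAL-H stops at a stable aluminium hemiaminal that releases the aldehyde (and auxiliary 1) only on work-up, and −78 °C should prevent over-reduction and epimerisation at C2.

Step 5
Reactants: 8 (2S,3R)-3-[(tert-butyldimethylsilyl)oxy]-2-methylhept-6-enal
Product: 9 (5R,6R)-5-[(tert-butyldimethylsilyl)oxy]-6-methyloct-1-en-7-yne
Conditions: dimethyl (1-diazo-2-oxopropyl)phosphonate, K2CO3, MeOH, 0 °C → rt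
Reagents that add atoms: dimethyl (1-diazo-2-oxopropyl)phosphonate, CC(=O)C(=[N+]=[N-])P(=O)(OC)OC
Why: Seyferth–Gilbert homologation in the Ohira–Bestmann variant, where the diazomethylphosphonate anion made in the flask adds to the aldehyde and loss of phosphate and N2 with 1,2-hydride shift gives the terminal alkyne under conditions mild enough to keep the α-stereocentre.

Step 6
Reactants: 9 (5R,6R)-5-[(tert-butyldimethylsilyl)oxy]-6-methyloct-1-en-7-yne
Product: 11 (1E,3R,4R)-4-[(tert-butyldimethylsilyl)oxy]-1-iodo-2,3-dimethylocta-1,7-diene, via (E)-alkenyldimethylalane 10 (not isolated)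
Conditions: AlMe3 (3 equiv), Cp2ZrCl2 (0.25 equiv), CH2Cl2, 0 °C → rt; then I2, THF, −30 → 0 °C
Reagents that add atoms: trimethylaluminium, C[Al](C)C; iodine, II
Why: Negishi zirconium-catalysed carboalumination adds CH3 and Al syn across the terminal alkyne with methyl on the internal carbon, and iodinolysis of the C–Al bond with retention should give the (E)-trisubstituted iodide while the isolated terminal alkene stays inert.

Step 7
Reactants: 11 (1E,3R,4R)-4-[(tert-butyldimethylsilyl)oxy]-1-iodo-2,3-dimethylocta-1,7-diene; 12 2-methylprop-2-enal (methacrolein, 8 equiv)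
Product: 13 (2E,6R,7R,8E)-6-[(tert-butyldimethylsilyl)oxy]-9-iodo-2,7,8-trimethylnona-2,8-dienal
Conditions: second-generation Hoveyda–Grubbs catalyst RuCl2(H2IMes)(=CH–C6H4-2-OiPr) (5 mol%), CH2Cl2, 40 °C
Reagents that add atoms: none
Why: Olefin cross-metathesis of the unhindered terminal alkene with excess methacrolein should give the thermodynamically preferred (E)-2-methyl enal, the hindered electron-poor iodoalkene being a spectator.

Step 8
Reactants: 13 (2E,6R,7R,8E)-6-[(tert-butyldimethylsilyl)oxy]-9-iodo-2,7,8-trimethylnona-2,8-dienal; 14 4,4,5,5-tetramethyl-2-[(1E)-prop-1-en-1-yl]-1,3,2-dioxaborolane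
Product: 15 (2E,6R,7R,8E,10E)-6-[(tert-butyldimethylsilyl)oxy]-2,7,8-trimethyldodeca-2,8,10-trienal
Conditions: PdCl2(dppf) (5 mol%), Cs2CO3, THF/H2O, rt, dark
Reagents that add atoms: none
Why: Suzuki–Miyaura coupling at the C–I bond proceeds with retention of both alkene geometries to give the (8E,10E)-diene, and room temperature keeps the enal intact and avoids premature thermal cyclisation.

Step 9
Reactants: 15 (2E,6R,7R,8E,10E)-6-[(tert-butyldimethylsilyl)oxy]-2,7,8-trimethyldodeca-2,8,10-trienal
Product: 16 (1R,2R,4aS,5R,6R,8aR)-6-[(tert-butyldimethylsilyl)oxy]-1,2,4a,5-tetramethyl-1,2,4a,5,6,7,8,8a-octahydronaphthalene-1-carbaldehyde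
Conditions: Me2AlCl (1.2 equiv), CH2Cl2, −78 → −30 °C; cold 1 M HCl quench
Reagents that add atoms: none
Why: Me2AlCl binds the aldehyde oxygen and the (E)-2-methyl enal adds across the 8,10-diene in a concerted, asynchronous [4+2] cycloaddition (type 1 intramolecular Diels–Alder reaction of a 1,7,9-decatriene; closest known reaction type: Lewis-acid-promoted cyclisation of (E,E,E)-2-methyl-2,8,10-trienals to trans-fused octalin carbaldehydes). Ring B closes as a six-membered chair made by the four-carbon tether when chain C3 bonds to chain C8 (the C8a–C4a fusion bond), and ring A closes as the new cyclohexene when chain C2 bonds to chain C11 (the C1–C2 bond), so both rings arise from an open chain in one operation. The C1/C8a relationship (CHO cis to H-8a) is copied from the E dienophile and the C2/C4a relationship (2-methyl trans to the angular methyl) from the 8E,10E diene, both by suprafacial addition, and the link between the two pairs comes from the CHO-endo, tether-exo transition state, which is the trans-fused one. The absolute sense comes from C6: its OTBS group has to sit equatorial on the chair tether because the axial position would be 1,3-syn to the methyl on chain C8, and the syn-related C7 methyl is then equatorial too, so one diene face is presented. The selectivities needed are endo (trans-fused) over exo (cis-fused) and one π-face, secured by Lewis-acid activation at low temperature and by the two equatorial tether substituents, with regiochemistry fixed by the tether. The endo transition state does bring the exo 2-methyl 1,3 to the inside methyl on chain C8 (they end 1,3-diaxial), a penalty that should be softened by the long peripheral C2–C11 bond of the asynchronous transition state.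

Step 10
Reactants: 16 (1R,2R,4aS,5R,6R,8aR)-6-[(tert-butyldimethylsilyl)oxy]-1,2,4a,5-tetramethyl-1,2,4a,5,6,7,8,8a-octahydronaphthalene-1-carbaldehyde
Product: 17 [(1R,2R,4aS,5R,6R,8aR)-6-[(tert-butyldimethylsilyl)oxy]-1,2,4a,5-tetramethyl-1,2,4a,5,6,7,8,8a-octahydronaphthalen-1-yl]methanol
Conditions: NaBH4, MeOH/CH2Cl2, 0 °C
Reagents that add atoms: none
Why: Borohydride reduction of the non-enolisable neopentyl aldehyde to the primary alcohol, with no stereocentre created or at risk.

Step 11
Reactants: 17 [(1R,2R,4aS,5R,6R,8aR)-6-[(tert-butyldimethylsilyl)oxy]-1,2,4a,5-tetramethyl-1,2,4a,5,6,7,8,8a-octahydronaphthalen-1-yl]methanol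
Product: 18 [(1R,2R,4aS,5R,6R,8aR)-6-[(tert-butyldimethylsilyl)oxy]-1,2,4a,5-tetramethyldecahydronaphthalen-1-yl]methanol
Conditions: H2 (1–4 atm), 10% Pd/C, EtOAc, rt
Reagents that add atoms: none
Why: Heterogeneous catalytic hydrogenation of the cis-disubstituted C3=C4 olefin, which creates no stereocentre and is done before the coumarin is attached so that its C3=C4 bond is never exposed to hydrogen.

Step 12
Reactants: 18 [(1R,2R,4aS,5R,6R,8aR)-6-[(tert-butyldimethylsilyl)oxy]-1,2,4a,5-tetramethyldecahydronaphthalen-1-yl]methanol; 19 7-bromo-2H-chromen-2-one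
Product: 20 7-{[(1R,2R,4aS,5R,6R,8aR)-6-[(tert-butyldimethylsilyl)oxy]-1,2,4a,5-tetramethyldecahydronaphthalen-1-yl]methoxy}-2H-chromen-2-one
Conditions: [Pd(allyl)Cl]2 (2.5 mol%), RockPhos (6 mol%), Cs2CO3 (1.5 equiv), toluene, 90 °C
Reagents that add atoms: none
Why: Palladium-catalysed C–O cross-coupling (Buchwald–Hartwig etherification) of a primary alcohol with an electron-poor aryl bromide forms the ether bond at the arene, so no substitution at the neopentyl carbon is required, and the bulky biaryl phosphine should favour C–O reductive elimination over β-hydride elimination while Cs2CO3 in toluene spares lactone and silyl ether.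

Step 13
Reactants: 20 7-{[(1R,2R,4aS,5R,6R,8aR)-6-[(tert-butyldimethylsilyl)oxy]-1,2,4a,5-tetramethyldecahydronaphthalen-1-yl]methoxy}-2H-chromen-2-one
Product: 21 7-{[(1R,2R,4aS,5R,6R,8aR)-6-hydroxy-1,2,4a,5-tetramethyldecahydronaphthalen-1-yl]methoxy}-2H-chromen-2-one
Conditions: HF·pyridine, pyridine, THF, 0 °C → rt
Reagents that add atoms: none
Why: Fluoride-driven cleavage of the silyl ether under buffered acidic conditions that the coumarin lactone and the aryl ether tolerate.

Step 14
Reactants: 21 7-{[(1R,2R,4aS,5R,6R,8aR)-6-hydroxy-1,2,4a,5-tetramethyldecahydronaphthalen-1-yl]methoxy}-2H-chromen-2-one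
Product: 22 7-{[(1R,2R,4aS,5R,8aR)-1,2,4a,5-tetramethyl-6-oxodecahydronaphthalen-1-yl]methoxy}-2H-chromen-2-one
Conditions: Dess–Martin periodinane, pyridine, CH2Cl2, 0 °C → rt
Reagents that add atoms: none
Why: Dess–Martin oxidation of the secondary alcohol under buffered, essentially neutral conditions should give the ketone without epimerising the adjacent C5 stereocentre, whose equatorial methyl was set in step 2.

**Compound list**

1 | (4S)-4-benzyl-1,3-thiazolidine-2-thione | S=C1N[C@@H](Cc2ccccc2)CS1 | starting material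
2 | propanoyl chloride | CCC(=O)Cl | starting material
3 | 1-[(4S)-4-benzyl-2-sulfanylidene-1,3-thiazolidin-3-yl]propan-1-one | CCC(=O)N1C(=S)SC[C@@H]1Cc1ccccc1 | intermediate
4 | pent-4-enal | C=CCCC=O | starting material
5 | trichlorotitanium (Z)-enolate of 3 | C/C=C(\O[Ti](Cl)(Cl)Cl)N1C(=S)SC[C@@H]1Cc1ccccc1 | intermediate
6 | (2S,3R)-1-[(4S)-4-benzyl-2-sulfanylidene-1,3-thiazolidin-3-yl]-3-hydroxy-2-methylhept-6-en-1-one | C=CCC[C@@H](O)[C@H](C)C(=O)N1C(=S)SC[C@@H]1Cc1ccccc1 | intermediate
7 | (2S,3R)-1-[(4S)-4-benzyl-2-sulfanylidene-1,3-thiazolidin-3-yl]-3-[(tert-butyldimethylsilyl)oxy]-2-methylhept-6-en-1-one | C=CCC[C@@H](O[Si](C)(C)C(C)(C)C)[C@H](C)C(=O)N1C(=S)SC[C@@H]1Cc1ccccc1 | intermediate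
8 | (2S,3R)-3-[(tert-butyldimethylsilyl)oxy]-2-methylhept-6-enal | C=CCC[C@@H](O[Si](C)(C)C(C)(C)C)[C@H](C)C=O | intermediate
9 | (5R,6R)-5-[(tert-butyldimethylsilyl)oxy]-6-methyloct-1-en-7-yne | C=CCC[C@@H](O[Si](C)(C)C(C)(C)C)[C@H](C)C#C | intermediate
10 | [(1E,3R,4R)-4-[(tert-butyldimethylsilyl)oxy]-2,3-dimethylocta-1,7-dien-1-yl]dimethylalane | C=CCC[C@@H](O[Si](C)(C)C(C)(C)C)[C@H](C)/C(C)=C/[Al](C)C | intermediate
11 | (1E,3R,4R)-4-[(tert-butyldimethylsilyl)oxy]-1-iodo-2,3-dimethylocta-1,7-diene | C=CCC[C@@H](O[Si](C)(C)C(C)(C)C)[C@H](C)/C(C)=C/I | intermediate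
12 | 2-methylprop-2-enal (methacrolein) | CC(=C)C=O | starting material
13 | (2E,6R,7R,8E)-6-[(tert-butyldimethylsilyl)oxy]-9-iodo-2,7,8-trimethylnona-2,8-dienal | O=C/C(C)=C/CC[C@@H](O[Si](C)(C)C(C)(C)C)[C@H](C)/C(C)=C/I | intermediate
14 | 4,4,5,5-tetramethyl-2-[(1E)-prop-1-en-1-yl]-1,3,2-dioxaborolane | C/C=C/B1OC(C)(C)C(C)(C)O1 | starting material
15 | (2E,6R,7R,8E,10E)-6-[(tert-butyldimethylsilyl)oxy]-2,7,8-trimethyldodeca-2,8,10-trienal | O=C/C(C)=C/CC[C@@H](O[Si](C)(C)C(C)(C)C)[C@H](C)/C(C)=C/C=C/C | intermediate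
16 | (1R,2R,4aS,5R,6R,8aR)-6-[(tert-butyldimethylsilyl)oxy]-1,2,4a,5-tetramethyl-1,2,4a,5,6,7,8,8a-octahydronaphthalene-1-carbaldehyde | C[C@@H]1C=C[C@@]2(C)[C@@H](CC[C@@H](O[Si](C)(C)C(C)(C)C)[C@@H]2C)[C@]1(C)C=O | intermediate
17 | [(1R,2R,4aS,5R,6R,8aR)-6-[(tert-butyldimethylsilyl)oxy]-1,2,4a,5-tetramethyl-1,2,4a,5,6,7,8,8a-octahydronaphthalen-1-yl]methanol | C[C@@H]1C=C[C@@]2(C)[C@@H](CC[C@@H](O[Si](C)(C)C(C)(C)C)[C@@H]2C)[C@]1(C)CO | intermediate
18 | [(1R,2R,4aS,5R,6R,8aR)-6-[(tert-butyldimethylsilyl)oxy]-1,2,4a,5-tetramethyldecahydronaphthalen-1-yl]methanol | C[C@@H]1CC[C@@]2(C)[C@@H](CC[C@@H](O[Si](C)(C)C(C)(C)C)[C@@H]2C)[C@]1(C)CO | intermediate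
19 | 7-bromo-2H-chromen-2-one | O=c1ccc2ccc(Br)cc2o1 | starting material
20 | 7-{[(1R,2R,4aS,5R,6R,8aR)-6-[(tert-butyldimethylsilyl)oxy]-1,2,4a,5-tetramethyldecahydronaphthalen-1-yl]methoxy}-2H-chromen-2-one | C[C@@H]1CC[C@@]2(C)[C@@H](CC[C@@H](O[Si](C)(C)C(C)(C)C)[C@@H]2C)[C@]1(C)COc1ccc2ccc(=O)oc2c1 | intermediate
21 | 7-{[(1R,2R,4aS,5R,6R,8aR)-6-hydroxy-1,2,4a,5-tetramethyldecahydronaphthalen-1-yl]methoxy}-2H-chromen-2-one | C[C@@H]1CC[C@@]2(C)[C@@H](CC[C@@H](O)[C@@H]2C)[C@]1(C)COc1ccc2ccc(=O)oc2c1 | intermediate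
22 | 7-{[(1R,2R,4aS,5R,8aR)-1,2,4a,5-tetramethyl-6-oxodecahydronaphthalen-1-yl]methoxy}-2H-chromen-2-one | C[C@@H]1CC[C@@]2(C)[C@@H](CCC(=O)[C@@H]2C)[C@]1(C)COc1ccc2ccc(=O)oc2c1 | target

**Step count and risks**

Total step count: 14. Longest linear sequence: 14 steps (1 → 22); the partners 2, 4, 12, 14 and 19 are purchased, so there is no separate branch.

Steps most likely to fail:

1. Step 9 (cyclisation). The endo, trans-fused closure may lose out to the exo, cis-fused closure, because only the former develops the 1,3-contact between the dienophile methyl and the inside diene methyl; the electron-rich trisubstituted diene may also isomerise or oligomerise under the Lewis acid. The fallback is a stepwise ionic (Gassman-type) Diels–Alder reaction. It sets out from 15, which is converted with 1,2-bis(trimethylsilyloxy)ethane and catalytic TMSOTf in CH2Cl2 at −78 °C (Noyori acetalisation) into 2-[(2E,6R,7R,8E,10E)-6-[(tert-butyldimethylsilyl)oxy]-7,8-dimethyldodeca-2,8,10-trien-2-yl]-1,3-dioxolane F1. Ionisation of the acetal with TMSOTf at −78 °C gives a 2-alkoxyallyl cation that should close ring B first through the all-equatorial chair and then ring A by collapse onto the allyl cation, giving 2-[(1R,2R,4aS,5R,6R,8aR)-6-[(tert-butyldimethylsilyl)oxy]-1,2,4a,5-tetramethyl-1,2,4a,5,6,7,8,8a-octahydronaphthalen-1-yl]-1,3-dioxolane F2. Mild hydrolysis (PPTS, acetone/H2O) comes back to the route at 16.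

2. Step 12 (aryl ether formation). Alkoxide transfer and reductive elimination may be slow with the hindered neopentyl alcohol, so that β-hydride elimination (oxidation of the alcohol, reduction of the aryl bromide) takes over. The fallback forms the bond at the alkyl carbon instead. It sets out from 18, which with Tf2O and pyridine in CH2Cl2 at −30 °C should give [(1R,2R,4aS,5R,6R,8aR)-6-[(tert-butyldimethylsilyl)oxy]-1,2,4a,5-tetramethyldecahydronaphthalen-1-yl]methyl trifluoromethanesulfonate F3. Displacement with 7-hydroxy-2H-chromen-2-one and Cs2CO3 in DMF at 40–60 °C comes back to the route at 20.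

3. Step 7 (cross-metathesis). Turnover with the electron-poor 1,1-disubstituted partner may be slow, the catalyst may decompose, or the E selectivity may be incomplete. The fallback is oxidative cleavage followed by a Wittig reaction. It sets out from 11, whose monosubstituted alkene is cleaved selectively (OsO4 cat., NaIO4, 2,6-lutidine, dioxane/H2O) to (4R,5R,6E)-4-[(tert-butyldimethylsilyl)oxy]-7-iodo-5,6-dimethylhept-6-enal F4. Olefination with 2-(triphenylphosphoranylidene)propanal in toluene at 80 °C comes back to the route at 13.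

**Further compounds**

F1 | step 9 | 2-[(2E,6R,7R,8E,10E)-6-[(tert-butyldimethylsilyl)oxy]-7,8-dimethyldodeca-2,8,10-trien-2-yl]-1,3-dioxolane | O1CCOC1/C(C)=C/CC[C@@H](O[Si](C)(C)C(C)(C)C)[C@H](C)/C(C)=C/C=C/C
F2 | step 9 | 2-[(1R,2R,4aS,5R,6R,8aR)-6-[(tert-butyldimethylsilyl)oxy]-1,2,4a,5-tetramethyl-1,2,4a,5,6,7,8,8a-octahydronaphthalen-1-yl]-1,3-dioxolane | C[C@@H]1C=C[C@@]2(C)[C@@H](CC[C@@H](O[Si](C)(C)C(C)(C)C)[C@@H]2C)[C@]1(C)C1OCCO1
F3 | step 12 | [(1R,2R,4aS,5R,6R,8aR)-6-[(tert-butyldimethylsilyl)oxy]-1,2,4a,5-tetramethyldecahydronaphthalen-1-yl]methyl trifluoromethanesulfonate | C[C@@H]1CC[C@@]2(C)[C@@H](CC[C@@H](O[Si](C)(C)C(C)(C)C)[C@@H]2C)[C@]1(C)COS(=O)(=O)C(F)(F)F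
F4 | step 7 | (4R,5R,6E)-4-[(tert-butyldimethylsilyl)oxy]-7-iodo-5,6-dimethylhept-6-enal | O=CCC[C@@H](O[Si](C)(C)C(C)(C)C)[C@H](C)/C(C)=C/I
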